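The runs were generated by integration on assumed constants, and the scatter is random.

I decided to judge both flasks by free X, not by Z, and to leave them shut for the full 10 h.

all flasks: Z 19 mM
- spring: X 18 mM; run made earlier
- autumn: X 29 mM; run made earlier
- Thursday's: X 28.0 mM; time 10 h
- Tuesday's: X 43.0 mM; time 10 h

| run | time / h | J / % | G / % | L / % | Z / % |
|---|---|---|---|---|---|
| spring | 0.500 | 7.9 | 0 | 0.2 | 92.2 |
| spring | 1.33 | 15.7 | 0 | 4.7 | 79.1 |
| spring | 2.50 | 21.6 | 1.0 | 8.6 | 68.5 |
| spring | 4.00 | 28.3 | 1.7 | 14.3 | 59.6 |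
| spring | 5.00 | 30.4 | 3.5 | 12.5 | 54.8 |
| spring | 8.00 | 34.9 | 6.0 | 10.8 | 44.1 |
| autumn | 1.33 | 21.5 | 1.6 | 11.8 | 68.0 |
| autumn | 2.50 | 26.3 | 2.0 | 19.2 | 55.3 |
| autumn | 4.00 | 29.4 | 6.0 | 23.5 | 42.0 |
| autumn | 5.00 | 33.5 | 3.8 | 28.0 | 36.5 |
| autumn | 6.00 | 34.1 | 7.9 | 25.0 | 31.7 |
| autumn | 8.00 | 38.0 | 9.9 | 24.7 | 26.5 |

(standard deviation of a reading: 1 percentage point)

- which of these there is most of at the end, counted by the Z in it, Thursday's (L / J / G / Z)
- which of these there is most of at the end, counted by the Z in it, Tuesday's (L / J / G / Z)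
- final amount of the leader among these, as a percentage of the Z charged, in Thursday's
- final amount of the leader among these, as a percentage of the Z charged, in Tuesday's

- L is meant together with its D
- solid, in amounts per volume of the solution: D
- steps that have been proposed: Z + X -> J; X + J <-> L; D <-> L; L <-> G

For whoever takes over: each flask turns Z and X into J, then L; L may crystallise as D and passes to G, which keeps L's two X. X was never read, so I reckoned it by balance. At the autumn run's last reading, J, L and G left 8.63 mM free, so the reading K = L/(J·X) was 0.0753 mM⁻¹; the spring run's last reading gave 0.0621 mM⁻¹.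

Freezing the autumn value (a pre-equilibrium), I named the balance point X* = 1/K, the free X at which J and L stand level: 13.3 mM. The autumn run's free X was already below X*, and Thursday's charge is close to that run's, so I expected J ahead of L in Thursday's. Tuesday's reaches X* after spending 1.56 X per Z charged; the autumn run had spent 1.07 by its last reading. Tuesday's, with more X, might spend more than that, so I leaned to L ahead of J in Tuesday's, but I put no amount on it. Don't add X: in this reckoning L/J follows free X.

The forecast named J at 40% for Thursday's and L at 42% for Tuesday's, reasoning “Crystallising D would then shelter L from reversal”.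

The flasks gave J at 40.7% in Thursday's and L at 41.8% in Tuesday's.

    Z + X → J (k = 0.00310 M⁻¹ s⁻¹)
    X + J ⇌ L (K = 89.0 M⁻¹, k = 0.00880 M⁻¹ s⁻¹)
    D ⇌ L, rate k3*(cs3 - [L]) while solid is left; crystals form when [L] > cs3 (solubility = 6.80 mM, k = 0.00490 s⁻¹)
    L ⇌ G (K = 2.40, k = 1.90 × 10⁻⁵ s⁻¹)

Free X ended at 6.87 mM in Thursday's, below X*, and at 14.2 mM in Tuesday's, above it. With all else as in Tuesday's, J and L stand level at 39.0 mM of X, less than Tuesday's charge. Tuesday's flask read at 25 h held 11.2 mM free X, below X*, so K gave L/J as 0.842; there G held most at 39.6%, and J at 30.3% stood above L at 29.0%.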